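**Plan**
- Retrosynthesis: first the three O–benzyl bonds are cut, then the C–B ester bond (B4 oxygen to the ring C carbonyl), then ring B at B4–B5, B6–B1 and B3–B4, then the diazo group, and last the B–A ester bond (ring A oxygen to the carbonyl on B1) at a β-keto ester stage.
- Forward: ring A comes ready-made from methyl atrarate and is esterified with an acylketene from tiglic acid and Meldrum's acid; ring B is then built on that ester by benzannulation; ring C (also from methyl atrarate) is attached last and all benzyl groups are removed together.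
- Enabling feature: ring B is a hexasubstituted 3-methoxyphenol with the carboxyl-bearing B1 para to the B4 oxygen and the B6 methoxy next to B1, which is the resorcinol monoether pattern a vinylketene (B1–B4) and 1-methoxypropyne (B5, B6) give.
- Stereochemistry: the target has no stereocentre, axis or stereogenic alkene; the E-alkene of tiglic acid ends in the arene and the transient stereocentres of the key step vanish on aromatisation.

Key step: step 10

Remark: the target is achiral, so the single compound drawn is the goal and no enantioselective step is needed.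

**Route**

Step 1
Reactants: 1 methyl 2,4-dihydroxy-3,6-dimethylbenzoate (methyl atrarate)
Product: 2 methyl 4-(benzyloxy)-2-hydroxy-3,6-dimethylbenzoate
Conditions: BnBr (1.05 equiv), K2CO3, acetone, reflux
Reagents that add atoms: benzyl bromide, BrCc1ccccc1
Why: Williamson etherification should take place at the free and more acidic 4-OH, because the 2-OH is hydrogen-bonded to the ester carbonyl and flanked by the 3-methyl group.

Step 2
Reactants: 2 methyl 4-(benzyloxy)-2-hydroxy-3,6-dimethylbenzoate
Product: 3 methyl 4-(benzyloxy)-2-methoxy-3,6-dimethylbenzoate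
Conditions: MeI (3 equiv), K2CO3, DMF, 50 °C
Reagents that add atoms: iodomethane, CI
Why: Williamson methylation of the chelated phenol, which a polar aprotic solvent and excess iodomethane should force to completion.

Step 3
Reactants: 3 methyl 4-(benzyloxy)-2-methoxy-3,6-dimethylbenzoate
Product: 4 4-(benzyloxy)-2-methoxy-3,6-dimethylbenzoic acid
Conditions: KOH, DMSO/H2O (4:1), 90 °C; then HCl, 0 °C
Reagents that add atoms: potassium hydroxide, [K+].[OH-]
Why: saponification of a 2,6-disubstituted benzoate needs poorly solvated hydroxide in hot aqueous DMSO, conditions that leave the benzyl and methyl ethers untouched.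

Step 4
Reactants: 4 4-(benzyloxy)-2-methoxy-3,6-dimethylbenzoic acid
Product: 5 4-hydroxy-2-methoxy-3,6-dimethylbenzoic acid
Conditions: H2 (1 atm), 10% Pd/C, EtOAc, rt
Reagents that add atoms: none
Why: catalytic hydrogenolysis of the aryl benzyl ether frees the 4-OH without touching the acid or the methyl ether.

Step 5
Reactants: 5 4-hydroxy-2-methoxy-3,6-dimethylbenzoic acid
Product: 6 benzyl 4-hydroxy-2-methoxy-3,6-dimethylbenzoate
Conditions: BnBr (1.05 equiv), KHCO3, DMF, rt
Reagents that add atoms: benzyl bromide, BrCc1ccccc1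
Why: chemoselective SN2 alkylation of the carboxylate, since hydrogen carbonate deprotonates the acid but not the phenol and O-alkylation of a hindered carboxylate is not slowed by the ortho groups.

Step 6
Reactants: 7 tiglic acid [(E)-2-methylbut-2-enoic acid]; 8 Meldrum's acid (2,2-dimethyl-1,3-dioxane-4,6-dione)
Product: 9 5-[(2E)-1-hydroxy-2-methylbut-2-en-1-ylidene]-2,2-dimethyl-1,3-dioxane-4,6-dione (tigloyl Meldrum's acid, enol form)
Conditions: DCC, DMAP, CH2Cl2, 0 °C to rt; cold aq. KHSO4 wash
Reagents that add atoms: none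
Why: carbodiimide/DMAP C-acylation of Meldrum's acid is standard, and the α,β-disubstituted enoyl group is a poor Michael acceptor, so C-acylation should dominate.

Step 7
Reactants: 9 tigloyl Meldrum's acid; 6 benzyl 4-hydroxy-2-methoxy-3,6-dimethylbenzoate
Product: 11 benzyl 2-methoxy-3,6-dimethyl-4-{[(4E)-4-methyl-3-oxohex-4-enoyl]oxy}benzoate, via acylketene 10 (not isolated)
Conditions: toluene, 100 °C
Reagents that add atoms: none
Why: thermal fragmentation of the acyl Meldrum's acid (loss of acetone and CO2) gives acylketene 10, whose unhindered sp carbon the phenol of 6 should capture to form the B–A ester before ring B exists.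

Step 8
Reactants: 11 aryl β-keto ester
Product: 12 benzyl 4-{[(4E)-2-diazo-4-methyl-3-oxohex-4-enoyl]oxy}-2-methoxy-3,6-dimethylbenzoate
Conditions: 4-acetamidobenzenesulfonyl azide, Et3N, MeCN, 0 °C to rt
Reagents that add atoms: 4-acetamidobenzenesulfonyl azide, CC(=O)Nc1ccc(cc1)S(=O)(=O)N=[N+]=[N-]
Why: Regitz diazo transfer to the doubly activated methylene proceeds under mild amine base that the aryl and benzyl esters tolerate.

Step 9
Reactants: 13 chloroacetaldehyde dimethyl acetal (2-chloro-1,1-dimethoxyethane)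
Product: 15 1-methoxyprop-1-yne, via sodium methoxyacetylide 14 (not isolated)
Conditions: NaNH2 (3 equiv), liq. NH3, −35 °C; then MeI, −35 °C to rt; distillation
Reagents that add atoms: iodomethane, CI
Why: double elimination (methanol, then HCl) with sodium amide gives the alkoxyacetylide, and its C-alkylation is the established route to 1-alkoxy-1-alkynes.

Step 10
Reactants: 12 diazo keto ester; 15 1-methoxyprop-1-yne (4 equiv)
Product: 20 benzyl 4-[(4-hydroxy-2-methoxy-3,5,6-trimethylbenzoyl)oxy]-2-methoxy-3,6-dimethylbenzoate (B–A didepside phenol), via vinylketene 16 (not isolated), via vinylcyclobutenone 17 (not isolated), via dienylketene 18 (not isolated), via cyclohexadienone 19 (not isolated)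
Conditions: hν (medium-pressure Hg lamp, Pyrex), toluene, 20 °C, 12 added slowly to 15; then 100 °C
Reagents that add atoms: none
Why: Proposed new method: photochemical Wolff rearrangement of 12 (1,2-shift of the but-2-en-2-yl group from the ketone carbonyl to the carbene carbon, which should be preferred over aryloxy migration) gives the ester-substituted vinylketene 16, whose sp carbon is attacked by the methyl-bearing carbon of the polarised ynol ether while the methoxy-bearing carbon closes on the α-carbon, so that a [2+2] cycloaddition forms B4–B5 and B6–B1 in cyclobutenone 17. Heating then drives the reversible 4π electrocyclic opening to dienylketene 18, the 6π electrocyclic closure that forms B3–B4 and closes ring B as the six-membered carbocycle (cyclohexadienone 19), and the irreversible tautomerisation to phenol 20. The closest known reaction is the Danheiser benzannulation of α,β-unsaturated α-diazo ketones with alkoxyalkynes to resorcinol monoethers, in which a vinylketene carrying an aryl ester on its α-carbon has not been documented. Regiochemistry rests on the donor polarisation of 15, which places the methoxy group at B6 beside the carboxyl-bearing B1 and the methyl group at B5. The step needs closure at the α-carbon in preference to hetero-[4+2] through the ester carbonyl and to direct closure at the diene terminus; the weakly basic aryl ester carbonyl oxygen, the out-of-plane twist of the fully substituted butenyl group, the non-polar solvent and a low stationary ketene concentration in excess 15 are relied on for that. The stereocentres of 17 and 19 are transient and disappear on aromatisation, so no stereochemistry has to be controlled.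

Step 11
Reactants: 1 methyl atrarate
Product: 21 methyl 2,4-bis(benzyloxy)-3,6-dimethylbenzoate
Conditions: BnBr (2.5 equiv), K2CO3, DMF, 70 °C
Reagents that add atoms: benzyl bromide, BrCc1ccccc1
Why: exhaustive Williamson benzylation, in which hot DMF and excess reagent should also alkylate the chelated 2-OH.

Step 12
Reactants: 21 methyl 2,4-bis(benzyloxy)-3,6-dimethylbenzoate
Product: 22 2,4-bis(benzyloxy)-3,6-dimethylbenzoic acid
Conditions: KOH, DMSO/H2O (4:1), 100 °C; then HCl, 0 °C
Reagents that add atoms: potassium hydroxide, [K+].[OH-]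
Why: saponification of the hindered benzoate with hydroxide in hot aqueous DMSO, to which the benzyl ethers are inert.

Step 13
Reactants: 22 2,4-bis(benzyloxy)-3,6-dimethylbenzoic acid (1.5 equiv); 20 B–A didepside phenol
Product: 24 benzyl 4-[(4-{[2,4-bis(benzyloxy)-3,6-dimethylbenzoyl]oxy}-2-methoxy-3,5,6-trimethylbenzoyl)oxy]-2-methoxy-3,6-dimethylbenzoate, via mixed anhydride 23 (not isolated)
Conditions: (CF3CO)2O, toluene, 0 °C to rt; aq. NaHCO3
Reagents that add atoms: none
Why: trifluoroacetic anhydride converts the 2,6-disubstituted acid into mixed anhydride 23, which ionises to a linear, unshielded acylium ion that the di-ortho-methyl phenol of 20 should capture (classical depside esterification), while benzyl ethers and esters tolerate the medium at room temperature.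

Step 14
Reactants: 24 tribenzyl-protected tridepside
Product: 25 4-[(4-{[2,4-dihydroxy-3,6-dimethylbenzoyl]oxy}-2-methoxy-3,5,6-trimethylbenzoyl)oxy]-2-methoxy-3,6-dimethylbenzoic acid (CNP0425440.0)
Conditions: H2 (1 atm), 10% Pd/C, EtOAc, rt
Reagents that add atoms: none
Why: hydrogenolysis should remove the benzyl ester and both benzyl ethers in one operation, while the two aryl ester links and the aryl methyl ethers are inert to H2/Pd-C.

**Compound list**

1 | methyl 2,4-dihydroxy-3,6-dimethylbenzoate (methyl atrarate) | COC(=O)c1c(C)cc(O)c(C)c1O | starting material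
2 | methyl 4-(benzyloxy)-2-hydroxy-3,6-dimethylbenzoate | COC(=O)c1c(C)cc(OCc2ccccc2)c(C)c1O | intermediate
3 | methyl 4-(benzyloxy)-2-methoxy-3,6-dimethylbenzoate | COC(=O)c1c(C)cc(OCc2ccccc2)c(C)c1OC | intermediate
4 | 4-(benzyloxy)-2-methoxy-3,6-dimethylbenzoic acid | COc1c(C)c(OCc2ccccc2)cc(C)c1C(=O)O | intermediate
5 | 4-hydroxy-2-methoxy-3,6-dimethylbenzoic acid | COc1c(C)c(O)cc(C)c1C(=O)O | intermediate
6 | benzyl 4-hydroxy-2-methoxy-3,6-dimethylbenzoate | COc1c(C)c(O)cc(C)c1C(=O)OCc1ccccc1 | intermediate
7 | tiglic acid, (E)-2-methylbut-2-enoic acid | C/C=C(\C)C(=O)O | starting material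
8 | Meldrum's acid, 2,2-dimethyl-1,3-dioxane-4,6-dione | CC1(C)OC(=O)CC(=O)O1 | starting material
9 | 5-[(2E)-1-hydroxy-2-methylbut-2-en-1-ylidene]-2,2-dimethyl-1,3-dioxane-4,6-dione | C/C=C(\C)C(O)=C1C(=O)OC(C)(C)OC1=O | intermediate
10 | (4E)-4-methylhexa-1,4-diene-1,3-dione (tigloylketene) | C/C=C(\C)C(=O)C=C=O | intermediate (not isolated)
11 | benzyl 2-methoxy-3,6-dimethyl-4-{[(4E)-4-methyl-3-oxohex-4-enoyl]oxy}benzoate | C/C=C(\C)C(=O)CC(=O)Oc1cc(C)c(C(=O)OCc2ccccc2)c(OC)c1C | intermediate
12 | benzyl 4-{[(4E)-2-diazo-4-methyl-3-oxohex-4-enoyl]oxy}-2-methoxy-3,6-dimethylbenzoate | C/C=C(\C)C(=O)C(=[N+]=[N-])C(=O)Oc1cc(C)c(C(=O)OCc2ccccc2)c(OC)c1C | intermediate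
13 | chloroacetaldehyde dimethyl acetal, 2-chloro-1,1-dimethoxyethane | COC(CCl)OC | starting material
14 | sodium methoxyacetylide | [Na+].[C-]#COC | intermediate (not isolated)
15 | 1-methoxyprop-1-yne | CC#COC | intermediate
16 | benzyl 2-methoxy-3,6-dimethyl-4-{[(3E)-3-methyl-2-(oxomethylidene)pent-3-enoyl]oxy}benzoate (vinylketene) | C/C=C(\C)C(=C=O)C(=O)Oc1cc(C)c(C(=O)OCc2ccccc2)c(OC)c1C | intermediate (not isolated)
17 | 4-[(benzyloxy)carbonyl]-3-methoxy-2,5-dimethylphenyl 1-[(E)-but-2-en-2-yl]-2-methoxy-3-methyl-4-oxocyclobut-2-ene-1-carboxylate (racemic at C1) | C/C=C(\C)C1(C(=O)Oc2cc(C)c(C(=O)OCc3ccccc3)c(OC)c2C)C(OC)=C(C)C1=O | intermediate (not isolated)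
18 | 4-[(benzyloxy)carbonyl]-3-methoxy-2,5-dimethylphenyl (2Z)-2-[(E)-but-2-en-2-yl]-3-methoxy-4-methyl-5-oxopenta-2,4-dienoate (dienylketene) | O=C=C(C)/C(OC)=C(/C(=O)Oc1cc(C)c(C(=O)OCc2ccccc2)c(OC)c1C)\C(C)=C\C | intermediate (not isolated)
19 | 4-[(benzyloxy)carbonyl]-3-methoxy-2,5-dimethylphenyl 6-methoxy-2,3,5-trimethyl-4-oxocyclohexa-1,5-diene-1-carboxylate (racemic at C3) | CC1C(=O)C(C)=C(OC)C(C(=O)Oc2cc(C)c(C(=O)OCc3ccccc3)c(OC)c2C)=C1C | intermediate (not isolated)
20 | benzyl 4-[(4-hydroxy-2-methoxy-3,5,6-trimethylbenzoyl)oxy]-2-methoxy-3,6-dimethylbenzoate | COc1c(C)c(OC(=O)c2c(C)c(C)c(O)c(C)c2OC)cc(C)c1C(=O)OCc1ccccc1 | intermediate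
21 | methyl 2,4-bis(benzyloxy)-3,6-dimethylbenzoate | COC(=O)c1c(C)cc(OCc2ccccc2)c(C)c1OCc1ccccc1 | intermediate
22 | 2,4-bis(benzyloxy)-3,6-dimethylbenzoic acid | Cc1cc(OCc2ccccc2)c(C)c(OCc2ccccc2)c1C(=O)O | intermediate
23 | 2,4-bis(benzyloxy)-3,6-dimethylbenzoic trifluoroacetic anhydride | Cc1cc(OCc2ccccc2)c(C)c(OCc2ccccc2)c1C(=O)OC(=O)C(F)(F)F | intermediate (not isolated)
24 | benzyl 4-[(4-{[2,4-bis(benzyloxy)-3,6-dimethylbenzoyl]oxy}-2-methoxy-3,5,6-trimethylbenzoyl)oxy]-2-methoxy-3,6-dimethylbenzoate | COc1c(C)c(OC(=O)c2c(C)c(C)c(OC(=O)c3c(C)cc(OCc4ccccc4)c(C)c3OCc3ccccc3)c(C)c2OC)cc(C)c1C(=O)OCc1ccccc1 | intermediate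
25 | 4-[(4-{[2,4-dihydroxy-3,6-dimethylbenzoyl]oxy}-2-methoxy-3,5,6-trimethylbenzoyl)oxy]-2-methoxy-3,6-dimethylbenzoic acid | COc1c(C)c(OC(=O)c2c(C)c(C)c(OC(=O)c3c(C)cc(O)c(C)c3O)c(C)c2OC)cc(C)c1C(=O)O | target

**Count**

Total steps: 14. Longest linear sequence: 10 steps (1, 2, 3, 4, 5, 7, 8, 10, 13, 14).

**Steps most likely to fail**

Step 10 (carries the new-method label). What may go wrong:
- After the first C–C bond forms, the ester-stabilised enolate may close through the ester oxygen or the diene terminus instead of the α-carbon.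
- The ester may rotate inwards in the 4π opening and divert material through an oxa-6π closure.
- The photogenerated carbene may add to the alkyne before the Wolff shift.

The fallback removes the ester from the ketene and uses the documented diazo ketone variant. It sets out from 15 and commercial (E)-3-methylpent-3-en-2-one F1 and returns at 24. Detrifluoroacetylative diazo transfer (LiHMDS, CF3CO2CH2CF3, THF, −78 °C, giving (E)-1,1,1-trifluoro-5-methylhept-5-ene-2,4-dione F2 without isolation; then MsN3, Et3N, H2O, MeCN) would give (E)-1-diazo-3-methylpent-3-en-2-one F3. Irradiation of F3 with 15 and heating should give 3-methoxy-2,5,6-trimethylphenol F4. Its only free ring position (para to OH, ortho to OMe) would be formylated (Cl2CHOMe, TiCl4, CH2Cl2, 0 °C; Rieche) to 4-hydroxy-2-methoxy-3,5,6-trimethylbenzaldehyde F5. Esterification of F5 with acid 22 (trifluoroacetic anhydride, toluene, through 23) would give 4-formyl-3-methoxy-2,5,6-trimethylphenyl 2,4-bis(benzyloxy)-3,6-dimethylbenzoate F6. Pinnick oxidation (NaClO2, NaH2PO4, 2-methyl-2-butene, t-BuOH/H2O) would give 4-{[2,4-bis(benzyloxy)-3,6-dimethylbenzoyl]oxy}-2-methoxy-3,5,6-trimethylbenzoic acid F7. Activation of F7 as its mixed trifluoroacetic anhydride F8 and capture by phenol 6 would then give 24. The price is that the B–A ester is made at the hindered stage.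

Step 13. What may go wrong: acyl transfer between two di-ortho-substituted partners may be slow, so that trifluoroacetylation of the phenol, C-acylation of electron-rich rings and slow acid-induced loss of benzyl groups compete. The fallback replaces acyl substitution by addition of the phenol to an unhindered ketene carbon. It sets out from 2 and 20 and returns at 25. Saponification of 2 (KOH, aq. DMSO, 90 °C; cold acidification) would give 4-(benzyloxy)-2-hydroxy-3,6-dimethylbenzoic acid F9. Acetonide formation (acetone, trifluoroacetic anhydride, CF3CO2H) would give 7-(benzyloxy)-2,2,5,8-tetramethyl-4H-1,3-benzodioxin-4-one F10. Irradiation of F10 at 300 nm in CH2Cl2 with 20 expels acetone and generates 3-(benzyloxy)-2,5-dimethyl-6-(oxomethylidene)cyclohexa-2,4-dien-1-one F11. This photochemical acylation through an o-quinone ketene is established for alcohols, including hindered ones. Addition of the phenol of 20 to F11 would give benzyl 4-[(4-{[4-(benzyloxy)-2-hydroxy-3,6-dimethylbenzoyl]oxy}-2-methoxy-3,5,6-trimethylbenzoyl)oxy]-2-methoxy-3,6-dimethylbenzoate F12. Hydrogenolysis of F12 (H2, Pd/C, EtOAc) would give 25.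

Step 7. What may go wrong: the weakly nucleophilic phenol may capture the acylketene too slowly, so that ketene dimerisation or cyclisation takes over, and incomplete C-acylation in step 6 would add to the loss. The fallback builds the β-keto ester by a decarboxylative Claisen condensation instead of ketene capture. It sets out from 6, 8 and 7 and returns at 11. Heating 6 with 8 (toluene, 100 °C) would open Meldrum's acid to 3-{4-[(benzyloxy)carbonyl]-3-methoxy-2,5-dimethylphenoxy}-3-oxopropanoic acid F13. Tiglic acid 7 and carbonyldiimidazole (THF, rt) would give (E)-1-(1H-imidazol-1-yl)-2-methylbut-2-en-1-one F14. Acylation of the magnesium enolate of F13 (MgCl2, Et3N, MeCN, rt) with F14, with loss of CO2 on acidic work-up (Masamune–Brooks conditions), would give 11.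

**Further compounds**

F1 | step 10 | (E)-3-methylpent-3-en-2-one | C/C=C(\C)C(C)=O
F2 | step 10 | (E)-1,1,1-trifluoro-5-methylhept-5-ene-2,4-dione | C/C=C(\C)C(=O)CC(=O)C(F)(F)F
F3 | step 10 | (E)-1-diazo-3-methylpent-3-en-2-one | C/C=C(\C)C(=O)C=[N+]=[N-]
F4 | step 10 | 3-methoxy-2,5,6-trimethylphenol | COc1cc(C)c(C)c(O)c1C
F5 | step 10 | 4-hydroxy-2-methoxy-3,5,6-trimethylbenzaldehyde | COc1c(C)c(O)c(C)c(C)c1C=O
F6 | step 10 | 4-formyl-3-methoxy-2,5,6-trimethylphenyl 2,4-bis(benzyloxy)-3,6-dimethylbenzoate | COc1c(C)c(OC(=O)c2c(C)cc(OCc3ccccc3)c(C)c2OCc2ccccc2)c(C)c(C)c1C=O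
F7 | step 10 | 4-{[2,4-bis(benzyloxy)-3,6-dimethylbenzoyl]oxy}-2-methoxy-3,5,6-trimethylbenzoic acid | COc1c(C)c(OC(=O)c2c(C)cc(OCc3ccccc3)c(C)c2OCc2ccccc2)c(C)c(C)c1C(=O)O
F8 | step 10 | 4-{[2,4-bis(benzyloxy)-3,6-dimethylbenzoyl]oxy}-2-methoxy-3,5,6-trimethylbenzoic trifluoroacetic anhydride | COc1c(C)c(OC(=O)c2c(C)cc(OCc3ccccc3)c(C)c2OCc2ccccc2)c(C)c(C)c1C(=O)OC(=O)C(F)(F)F
F9 | step 13 | 4-(benzyloxy)-2-hydroxy-3,6-dimethylbenzoic acid | Cc1cc(OCc2ccccc2)c(C)c(O)c1C(=O)O
F10 | step 13 | 7-(benzyloxy)-2,2,5,8-tetramethyl-4H-1,3-benzodioxin-4-one | Cc1cc(OCc2ccccc2)c(C)c2OC(C)(C)OC(=O)c12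
F11 | step 13 | 3-(benzyloxy)-2,5-dimethyl-6-(oxomethylidene)cyclohexa-2,4-dien-1-one | O=C=C1C(C)=CC(OCc2ccccc2)=C(C)C1=O
F12 | step 13 | benzyl 4-[(4-{[4-(benzyloxy)-2-hydroxy-3,6-dimethylbenzoyl]oxy}-2-methoxy-3,5,6-trimethylbenzoyl)oxy]-2-methoxy-3,6-dimethylbenzoate | COc1c(C)c(OC(=O)c2c(C)c(C)c(OC(=O)c3c(C)cc(OCc4ccccc4)c(C)c3O)c(C)c2OC)cc(C)c1C(=O)OCc1ccccc1
F13 | step 7 | 3-{4-[(benzyloxy)carbonyl]-3-methoxy-2,5-dimethylphenoxy}-3-oxopropanoic acid | OC(=O)CC(=O)Oc1cc(C)c(C(=O)OCc2ccccc2)c(OC)c1C
F14 | step 7 | (E)-1-(1H-imidazol-1-yl)-2-methylbut-2-en-1-one | C/C=C(\C)C(=O)n1ccnc1
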